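**Retrosynthetic overview**
- Feature: C3 carries CH3, OH and two arms, C2H2–C1(=O)–ring A and C4H–C(=O)–ring C. Both arenes are the same 2-acyl-3,5-dioxygenated phenyl unit with one ortho carbon substituent (C4 at C4a of ring A; the pyranonylmethyl group at C6' of ring C). Without the C4–C4a bond and the side chain, a mirror plane runs through C3.
- Last disconnections: the C6'–CH2 bond of ring C (sp2–sp3 cross-coupling with a metallated 6-methylpyranone) and all O-benzyl groups.
- Central disconnection: C4–C4a, closing ring B by a desymmetrising intramolecular ketone α-arylation of an achiral bis(bromoaryl) diketone, which sets C3 and C4.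
- The diketone comes from two molecules of one bromo-aldehyde and a 2-methylenepropane-1,3-diyl unit; hydration of the alkene gives C3–OH/CH3. Ring order: rings A and C and the pyranone are bought; ring B is the only ring made.

Key step: step 7

Remark on the chemistry: which hand of the bisphosphine leads to the (3R,4S) series cannot be predicted with confidence; the DTBM-SEGPHOS enantiomer that furnishes it is to be used, once the first run shows the sense.

**Step 1**
Reactants: 1 5-bromoresorcinol; 2 benzyl bromide (2 equiv)
Product: 3 1,3-bis(benzyloxy)-5-bromobenzene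
Conditions: K2CO3, DMF, 60 °C
Reagents that add atoms: none
Why: Williamson O-alkylation of both phenols, each by one molecule of the reactive benzylic halide, under carbonate base.

**Step 2**
Reactants: 3 1,3-bis(benzyloxy)-5-bromobenzene
Product: 5 2,4-bis(benzyloxy)-6-bromobenzaldehyde, via aryl iminium dichlorophosphate 4 (not isolated)
Conditions: POCl3, DMF, 0→90 °C; then ice/H2O
Reagents that add atoms: N,N-dimethylformamide CN(C)C=O (formyl carbon; its nitrogen stays only in 4); water O (aldehyde oxygen); POCl3 O=P(Cl)(Cl)Cl (counter-ion of 4 only)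
Why: Vilsmeier–Haack formylation should attack the position para to one benzyloxy group and ortho to the other (next to bromine), which is less crowded than the carbon between the two ethers, and the iminium salt is hydrolysed on work-up.

**Step 3**
Reactants: 5 2,4-bis(benzyloxy)-6-bromobenzaldehyde (2 equiv); 6 3-bromo-2-(bromomethyl)prop-1-ene
Product: 8 1,5-bis[2,4-bis(benzyloxy)-6-bromophenyl]-3-methylidenepentane-1,5-diol (meso/racemic mixture), via mono-adduct allylic bromide 7 (not isolated)
Conditions: In powder, THF/H2O (3:1), rt→40 °C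
Reagents that add atoms: none
Why: Indium-mediated Barbier allylation run twice in one flask, in which the allylindium from 6 adds to one aldehyde and the remaining allylic bromide of 7 is metallated and adds to a second; the aqueous medium keeps the carbinol protonated so that closure to a methylenetetrahydrofuran should not compete, and the two uncontrolled carbinol centres are erased in step 5.

**Step 4**
Reactants: 8 the methylidene diol
Product: 9 1,5-bis[2,4-bis(benzyloxy)-6-bromophenyl]-3-methylpentane-1,3,5-triol (diastereomer mixture)
Conditions: Co(acac)2 (cat.), PhSiH3, O2 (1 atm), THF, rt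
Reagents that add atoms: dioxygen O=O
Why: Mukaiyama hydration, in which a cobalt hydride delivers H to the terminal carbon of the 1,1-disubstituted alkene and the tertiary C3 radical is trapped by O2 and reduced to the Markovnikov alcohol; free alcohols, aryl bromides and benzyl ethers should be inert, and the diastereomers are carried on together.

**Step 5**
Reactants: 9 the triol mixture
Product: 10 1,5-bis[2,4-bis(benzyloxy)-6-bromophenyl]-3-hydroxy-3-methylpentane-1,5-dione (achiral)
Conditions: Dess–Martin periodinane, NaHCO3, CH2Cl2, 0 °C→rt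
Reagents that add atoms: none
Why: Dess–Martin oxidation converts only the two secondary benzylic carbinols (the tertiary C3–OH cannot be oxidised) under buffered neutral conditions that should spare the β-hydroxy ketone from dehydration and retro-aldol cleavage, so all diastereomers of 9 converge on one achiral diketone.

**Step 6**
Reactants: 10 the 3-hydroxy diketone
Product: 11 3-[(benzyloxy)methoxy]-1,5-bis[2,4-bis(benzyloxy)-6-bromophenyl]-3-methylpentane-1,5-dione (achiral key-step precursor)
Conditions: BnOCH2Cl, i-Pr2NEt, Bu4NI (cat.), CH2Cl2, 40 °C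
Reagents that add atoms: benzyl chloromethyl ether ClCOCc1ccccc1
Why: Alkoxymethylation of the tertiary alcohol by a chloromethyl ether with a hindered amine that is too weak to enolise the aryl ketones gives an acetal ether that blocks retro-aldol cleavage and O-arylation in step 7 and is removed by hydrogenolysis at the end.

**Step 7**
Reactants: 11 the achiral bis(bromoaryl) diketone
Product: 12 (3R,4S)-6,8-bis(benzyloxy)-3-[(benzyloxy)methoxy]-4-[2,4-bis(benzyloxy)-6-bromobenzoyl]-3-methyl-3,4-dihydronaphthalen-1(2H)-one
Conditions: Pd2(dba)3 (2.5 mol%), DTBM-SEGPHOS (6 mol%, enantiomer chosen for the 3R configuration), K3PO4 (1.5 equiv), toluene, 50 °C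
Reagents that add atoms: none
Why: Proposed new method: zerovalent palladium carrying the chiral bisphosphine inserts into one C–Br bond, phosphate removes an α-proton from the ketone of the other arm once that ketone is bound to the arylpalladium bromide, and C(sp2)–C(sp3) reductive elimination from the seven-membered aryl–palladium–C-enolate palladacycle (Pd, C4a, C8a, C1, C2, C3, C4) forms C4–C4a; the closest known reaction type is the enantioselective intramolecular palladium-catalysed α-arylation that desymmetrises a prochiral diketone carrying a single haloarene, whereas here each arm is donor and acceptor at once. Ring B closes as a six-membered ring with the enolate C=C exocyclic to it, and only the cross-arm mode is open, because the CH2 of the arm that holds palladium could give only a four-membered ring, O-arylation would need an eight-membered ring, and a second closure from the surviving bromide would have to build a bridged bicyclo[3.3.1] array. C3 is set by the catalyst, since the arm whose bromide is spent becomes C1/C2 and the arm that is enolised becomes C4, so the choice between the two enantiotopic bromoaryl ketone arms is the choice between 3R and 3S. C4 is set by the substrate, the aroyl group settling trans to the C3 methyl (cis to the smaller C3 oxygen), and the acidic C4–H allows a cis fraction to equilibrate under the phosphate. The step needs group selectivity between two C–Br bonds that lie four bonds from C3; what the substrate offers for this is the 1,5-dicarbonyl spacing, which can hold the carbonyl of the second arm on palladium in a C3-containing chelate while the C–Br bond breaks, and this selection, not the ring closure, is the uncertain point. It also needs coupling of the enolate to outrun expulsion of the C3 oxygen, which the acetal ether, the weak heterogeneous base and the low temperature are chosen to secure.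

**Step 8**
Reactants: 13 triacetic acid lactone (4-hydroxy-6-methyl-2H-pyran-2-one); 2 benzyl bromide
Product: 14 4-(benzyloxy)-6-methyl-2H-pyran-2-one
Conditions: K2CO3, DMF, rt
Reagents that add atoms: none
Why: Williamson-type O-alkylation of the vinylogous acid in a polar aprotic solvent should favour the 4-alkoxy-2-pyranone over C3-benzylation and over the 2-alkoxy-4-pyranone isomer.

**Step 9**
Reactants: 12 the ring C bromide; 14 4-(benzyloxy)-6-methyl-2H-pyran-2-one
Product: 17 (3R,4S)-6,8-bis(benzyloxy)-3-[(benzyloxy)methoxy]-4-{2,4-bis(benzyloxy)-6-{[4-(benzyloxy)-2-oxo-2H-pyran-6-yl]methyl}benzoyl}-3-methyl-3,4-dihydronaphthalen-1(2H)-one, via lithiated pyranone 15 (not isolated), via pyranonylmethylzinc bromide 16 (not isolated)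
Conditions: 14, LiN(SiMe3)2, THF, −78 °C; ZnBr2, −78→0 °C; then 12, Pd(OAc)2 (5 mol%), SPhos (10 mol%), THF, 25→45 °C
Reagents that add atoms: LiN(SiMe3)2 [Li]N([Si](C)(C)C)[Si](C)(C)C (lithium of 15 only); ZnBr2 Br[Zn]Br (zinc and bromine of 16 only)
Why: Lateral deprotonation of the 6-methyl group gives the fully conjugated anion, transmetallation gives a heterobenzylic (vinylogous Reformatsky) zinc reagent that should be too weakly basic to enolise the ketones of 12, and Negishi coupling joins its exocyclic CH2 to C6' of ring C without touching C3 or C4.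

**Step 10**
Reactants: 17 the fully protected coupling product
Product: 19 (3R,4S)-4-{2,4-dihydroxy-6-[(4-hydroxy-2-oxo-2H-pyran-6-yl)methyl]benzoyl}-3,6,8-trihydroxy-3-methyl-3,4-dihydronaphthalen-1(2H)-one (CNP0197349.1), via C3-hemiformal 18 (not isolated)
Conditions: H2 (1 atm), 10% Pd/C, EtOAc/THF (1:1), rt; filter, concentrate
Reagents that add atoms: none
Why: Neutral hydrogenolysis cleaves the five O-benzyl ethers and the benzyl group of the acetal, the C3 hemiformal then loses formaldehyde, and the absence of acid and base should protect the tertiary β-hydroxy ketone from dehydration to a naphthol and C4 from epimerisation.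

**Compound list**
1 | 5-bromoresorcinol | Oc1cc(O)cc(Br)c1 | starting material
2 | benzyl bromide | BrCc1ccccc1 | starting material
3 | 1,3-bis(benzyloxy)-5-bromobenzene | Brc1cc(OCc2ccccc2)cc(OCc2ccccc2)c1 | intermediate
4 | [2,4-bis(benzyloxy)-6-bromobenzylidene]dimethyliminium dichlorophosphate (not isolated) | C[N+](C)=Cc1c(Br)cc(OCc2ccccc2)cc1OCc1ccccc1.[O-]P(=O)(Cl)Cl | intermediate
5 | 2,4-bis(benzyloxy)-6-bromobenzaldehyde | O=Cc1c(Br)cc(OCc2ccccc2)cc1OCc1ccccc1 | intermediate
6 | 3-bromo-2-(bromomethyl)prop-1-ene | C=C(CBr)CBr | starting material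
7 | 1-[2,4-bis(benzyloxy)-6-bromophenyl]-3-(bromomethyl)but-3-en-1-ol, racemic (not isolated) | C=C(CBr)CC(O)c1c(Br)cc(OCc2ccccc2)cc1OCc1ccccc1 | intermediate
8 | 1,5-bis[2,4-bis(benzyloxy)-6-bromophenyl]-3-methylidenepentane-1,5-diol, mixture of the meso and the racemic diastereomer (carbinol centres undefined) | C=C(CC(O)c1c(Br)cc(OCc2ccccc2)cc1OCc1ccccc1)CC(O)c1c(Br)cc(OCc2ccccc2)cc1OCc1ccccc1 | intermediate
9 | 1,5-bis[2,4-bis(benzyloxy)-6-bromophenyl]-3-methylpentane-1,3,5-triol, mixture of two meso forms and the racemic pair (centres undefined) | CC(O)(CC(O)c1c(Br)cc(OCc2ccccc2)cc1OCc1ccccc1)CC(O)c1c(Br)cc(OCc2ccccc2)cc1OCc1ccccc1 | intermediate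
10 | 1,5-bis[2,4-bis(benzyloxy)-6-bromophenyl]-3-hydroxy-3-methylpentane-1,5-dione, achiral | CC(O)(CC(=O)c1c(Br)cc(OCc2ccccc2)cc1OCc1ccccc1)CC(=O)c1c(Br)cc(OCc2ccccc2)cc1OCc1ccccc1 | intermediate
11 | 3-[(benzyloxy)methoxy]-1,5-bis[2,4-bis(benzyloxy)-6-bromophenyl]-3-methylpentane-1,5-dione, achiral | CC(OCOCc1ccccc1)(CC(=O)c1c(Br)cc(OCc2ccccc2)cc1OCc1ccccc1)CC(=O)c1c(Br)cc(OCc2ccccc2)cc1OCc1ccccc1 | intermediate
12 | (3R,4S)-6,8-bis(benzyloxy)-3-[(benzyloxy)methoxy]-4-[2,4-bis(benzyloxy)-6-bromobenzoyl]-3-methyl-3,4-dihydronaphthalen-1(2H)-one | C[C@@]1(OCOCc2ccccc2)CC(=O)c2c(OCc3ccccc3)cc(OCc3ccccc3)cc2[C@@H]1C(=O)c1c(OCc2ccccc2)cc(OCc2ccccc2)cc1Br | intermediate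
13 | triacetic acid lactone (4-hydroxy-6-methyl-2H-pyran-2-one) | Cc1cc(O)cc(=O)o1 | starting material
14 | 4-(benzyloxy)-6-methyl-2H-pyran-2-one | Cc1cc(OCc2ccccc2)cc(=O)o1 | intermediate
15 | [4-(benzyloxy)-2-oxo-2H-pyran-6-yl]methyllithium (not isolated) | [Li]Cc1cc(OCc2ccccc2)cc(=O)o1 | intermediate
16 | {[4-(benzyloxy)-2-oxo-2H-pyran-6-yl]methyl}zinc bromide (not isolated) | Br[Zn]Cc1cc(OCc2ccccc2)cc(=O)o1 | intermediate
17 | (3R,4S)-6,8-bis(benzyloxy)-3-[(benzyloxy)methoxy]-4-{2,4-bis(benzyloxy)-6-{[4-(benzyloxy)-2-oxo-2H-pyran-6-yl]methyl}benzoyl}-3-methyl-3,4-dihydronaphthalen-1(2H)-one | C[C@@]1(OCOCc2ccccc2)CC(=O)c2c(OCc3ccccc3)cc(OCc3ccccc3)cc2[C@@H]1C(=O)c1c(OCc2ccccc2)cc(OCc2ccccc2)cc1Cc1cc(OCc2ccccc2)cc(=O)o1 | intermediate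
18 | (3R,4S)-4-{2,4-dihydroxy-6-[(4-hydroxy-2-oxo-2H-pyran-6-yl)methyl]benzoyl}-6,8-dihydroxy-3-(hydroxymethoxy)-3-methyl-3,4-dihydronaphthalen-1(2H)-one (not isolated) | C[C@@]1(OCO)CC(=O)c2c(O)cc(O)cc2[C@@H]1C(=O)c1c(O)cc(O)cc1Cc1cc(O)cc(=O)o1 | intermediate
19 | (3R,4S)-4-{2,4-dihydroxy-6-[(4-hydroxy-2-oxo-2H-pyran-6-yl)methyl]benzoyl}-3,6,8-trihydroxy-3-methyl-3,4-dihydronaphthalen-1(2H)-one (CNP0197349.1) | C[C@@]1(O)CC(=O)c2c(O)cc(O)cc2[C@@H]1C(=O)c1c(O)cc(O)cc1Cc1cc(O)cc(=O)o1 | target

**Totals**
Total step count: 10. Longest linear sequence: 9 steps (steps 1 to 7, then 9 and 10); step 8 is a one-step branch.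

**Steps most likely to fail**

Step 7. Two processes threaten it. The catalyst may fail to distinguish the enantiotopic arms at oxidative addition, so that both enantiomers form. The enolate, or the more acidic product, may expel the C3 oxygen, after which ring B aromatises. The fallback uses known chemistry; it replaces catalyst-controlled arm selection by an unselective closure plus a separation, and the free enolate by an enol silane. It sets out from 11. LiN(SiMe3)2 in the presence of Me3SiCl (THF, −78 °C, internal quench) should give the (1Z,4Z)-bis(trimethylsilyl enol ether) F1. Palladium-catalysed intramolecular arylation of the enol silane under fluoride activation (Pd2(dba)3, P(t-Bu)3, Bu3SnF, toluene, 60 °C), followed by a buffered aqueous work-up that hydrolyses the second enol silane, should give the racemic trans tetralone, that is 12 together with its (3S,4R) enantiomer F2. Preparative HPLC on a chiral stationary phase removes F2, and the route is rejoined at 12.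

Step 9. The acidic C4–H may protonate the zinc reagent, which destroys it and opens the way to loss of the C3 oxygen. The dienolate may couple through a ring carbon instead of the exocyclic CH2, or add to a ketone. The fallback replaces the basic organozinc by an isolable, non-basic tin reagent. It sets out from 14: deprotonation with LiN(SiMe3)2 (THF, −78 °C) and quenching with Bu3SnCl should give 4-(benzyloxy)-6-[(tributylstannyl)methyl]-2H-pyran-2-one F3. Stille coupling of F3 with 12 (Pd(PPh3)4, CuI, DMF, 60 °C) rejoins the route at 17.

Step 10. The pyranone C5=C6 bond or an aryl ketone may be reduced before the last benzyl ether is cleaved, or the C3 hemiformal may persist. The fallback is non-reductive: it sets out from 17 and uses BCl3 with pentamethylbenzene as cation scavenger (CH2Cl2, −78 °C, then aqueous NaHCO3) to cleave all benzyl ethers and the acetal, arriving directly at 19 (no new compound: F0).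

**Further compounds**
F1 | step 7 | (1Z,4Z)-3-[(benzyloxy)methoxy]-1,5-bis[2,4-bis(benzyloxy)-6-bromophenyl]-3-methyl-1,5-bis(trimethylsilyloxy)penta-1,4-diene | CC(OCOCc1ccccc1)(/C=C(\O[Si](C)(C)C)c1c(Br)cc(OCc2ccccc2)cc1OCc1ccccc1)/C=C(\O[Si](C)(C)C)c1c(Br)cc(OCc2ccccc2)cc1OCc1ccccc1
F2 | step 7 | (3S,4R)-enantiomer of 12, formed as half of the racemate | C[C@]1(OCOCc2ccccc2)CC(=O)c2c(OCc3ccccc3)cc(OCc3ccccc3)cc2[C@H]1C(=O)c1c(OCc2ccccc2)cc(OCc2ccccc2)cc1Br
F3 | step 9 | 4-(benzyloxy)-6-[(tributylstannyl)methyl]-2H-pyran-2-one | CCCC[Sn](CCCC)(CCCC)Cc1cc(OCc2ccccc2)cc(=O)o1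
F0 | step 10 | none | none
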